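The route rests on cutting the C4–C4a bond of ring C. In the target the C4 carbonyl sits on C4a, the ring A carbon between C5–O and C8a–O1. C8, the other carbon ortho to O1, is filled by the prenyl group, so an iodine on C4a marks the one possible site of closure. Iodine–lithium exchange makes C4a nucleophilic. Its attack on a tethered N-methoxy-N-methylamide forms C4–C4a, closes ring C and installs the ketone in one operation, with the C2 stereocentre already in place. The precursor is an (S)-3-aryl-3-(2-iodoaryloxy)propanoic Weinreb amide whose C2–O1 bond comes from an iridium-catalysed asymmetric allylic etherification.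

Key step: step 16

Assumption: in step 12 the (Sa,Sc,Sc) ligand is taken to steer the aryloxide to the allyl face that gives the (S) ether. If the sense is opposite for this substrate, the equally available (Ra,Rc,Rc) antipode is used and nothing else changes.

Remark on ring B: it is the linear, 6,7-substituted 2,2-dimethylchromene. A propargyl ether Claisen sequence on a 4-O-propargylated salicylaldehyde closes at the carbon between the two oxygens and gives the angular isomer. The pyran ring is therefore bought in as a chromanone, and the carbon that becomes C2 is added by ortho-formylation.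

Remark on protecting groups: MOM stays on O5 because it chelates the aryllithium, whereas a silyl ether there would invite O-to-C silyl migration. The same group on O2' allows a single final step.

Remark on handling: every compound from the allyl ether to the flavanone holds a doubly activated benzylic C–O bond. These compounds are kept free of acid and purified on Et3N-deactivated silica.

Abbreviations used in names:
- ArA–O = 2-iodo-5-methoxy-3-(methoxymethoxy)-6-(3-methylbut-2-enyl)phenoxy
- ArB = 7-(methoxymethoxy)-2,2-dimethyl-2H-chromen-6-yl

**Ring A (steps 1–5)**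

Step 1
Reactants: 1 5-methoxyresorcinol
Product: 2 2-iodo-5-methoxybenzene-1,3-diol
Conditions: I2 (1.0 equiv), NaHCO3, H2O–THF, 0 °C
Reagents that add atoms: iodine, II
Why: Electrophilic aromatic iodination of the phenoxide in aqueous bicarbonate goes, as is usual for resorcinols under these conditions, to the carbon flanked by both hydroxyl groups, and one equivalent of iodine at 0 °C should hold the reaction at the mono-iodide.

Step 2
Reactants: 2 2-iodo-5-methoxybenzene-1,3-diol
Product: 3 2-iodo-5-methoxy-3-(methoxymethoxy)phenol
Conditions: MOMCl (1.0 equiv), i-Pr2NEt, CH2Cl2, 0 °C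
Reagents that add atoms: chloromethyl methyl ether, COCCl
Why: MOM ether formation by O-alkylation of two equivalent hydroxyl groups with one equivalent of reagent should give the mono-ether as the main part of a statistical mixture, and under- and over-alkylated material differs enough in polarity to be separated and recycled.

Step 3
Reactants: 3 2-iodo-5-methoxy-3-(methoxymethoxy)phenol; 4 3-chloro-3-methylbut-1-yne
Product: 5 2-iodo-5-methoxy-1-(methoxymethoxy)-3-[(2-methylbut-3-yn-2-yl)oxy]benzene
Conditions: CuCl2·2H2O (1 mol %), DBU, MeCN, 0 °C
Reagents that add atoms: none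
Why: Copper-catalysed propargylic etherification of a phenol with a tertiary propargylic chloride forms the hindered tertiary C–O bond at 0 °C, a temperature at which the aryl iodide and the MOM ether are inert.

Step 4
Reactants: 5 2-iodo-5-methoxy-1-(methoxymethoxy)-3-[(2-methylbut-3-yn-2-yl)oxy]benzene
Product: 6 2-iodo-5-methoxy-1-(methoxymethoxy)-3-[(2-methylbut-3-en-2-yl)oxy]benzene
Conditions: H2 (1 atm), Pd/CaCO3 poisoned with Pb(OAc)2, quinoline, EtOAc, rt
Reagents that add atoms: none
Why: Lindlar-type semihydrogenation should stop after one equivalent of H2 because the poisoned palladium surface binds the terminal alkyne much more strongly than the alkene formed, and so deactivated a catalyst is not expected to cleave the aryl C–I bond.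

Step 5
Reactants: 6 2-iodo-5-methoxy-1-(methoxymethoxy)-3-[(2-methylbut-3-en-2-yl)oxy]benzene
Product: 8 2-iodo-5-methoxy-3-(methoxymethoxy)-6-(3-methylbut-2-enyl)phenol, via cyclohexadienone 7 (not isolated)
Conditions: N,N-diethylaniline, 130 °C
Reagents that add atoms: none
Why: Aromatic Claisen rearrangement of the 1,1-dimethylallyl ether can end productively only at the one free ortho carbon, since the other carries iodine, so the [3,3] shift turns the tertiary allyl unit into a prenyl group and tautomerisation of dienone 7 restores the phenol, while the amine solvent excludes acid that could split off isoprene or cyclise the product.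

**Ring B (steps 6–11)**

Step 6
Reactants: 9 7-hydroxy-2,2-dimethylchroman-4-one
Product: 11 2,2-dimethyl-2H-chromen-7-ol, via chromane-4,7-diol 10 (not isolated)
Conditions: NaBH4 (excess), EtOH–THF, 0 °C to rt; then 2 M HCl, Et2O, rt
Reagents that add atoms: none
Why: Borohydride reduction of the aryl ketone followed by acid-catalysed E1 dehydration, which is easy because the C4 benzylic cation is stabilised by the para oxygen at C7, should give the chromene, and the stereocentre of racemic 10 disappears with the loss of water.

Step 7
Reactants: 11 2,2-dimethyl-2H-chromen-7-ol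
Product: 12 7-hydroxy-2,2-dimethyl-2H-chromene-6-carbaldehyde
Conditions: MgCl2, Et3N, (CH2O)n, MeCN, reflux; dilute HCl work-up
Reagents that add atoms: paraformaldehyde (reacts as formaldehyde), C=O
Why: Casnati–Skattebøl ortho-formylation delivers formaldehyde inside a magnesium phenoxide chelate and so only to a carbon ortho to the hydroxyl, and of the two such carbons the open C6 (para to the ring oxygen) should react rather than C8, which is squeezed between two oxygens, fixing the linear ring B pattern.

Step 8
Reactants: 12 7-hydroxy-2,2-dimethyl-2H-chromene-6-carbaldehyde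
Product: 13 7-(methoxymethoxy)-2,2-dimethyl-2H-chromene-6-carbaldehyde
Conditions: MOMCl (excess), i-Pr2NEt, CH2Cl2, 0 °C to rt
Reagents that add atoms: chloromethyl methyl ether, COCCl
Why: MOM ether formation by O-alkylation should go to completion with excess reagent, because the hydrogen-bonded salicylaldehyde hydroxyl reacts slowly but is the only nucleophile present.

Step 9
Reactants: 13 7-(methoxymethoxy)-2,2-dimethyl-2H-chromene-6-carbaldehyde
Product: 14 ethyl (E)-3-(ArB)prop-2-enoate
Conditions: (EtO)2P(O)CH2CO2Et, NaH, THF, 0 °C to rt
Reagents that add atoms: triethyl phosphonoacetate, CCOC(=O)CP(=O)(OCC)OCC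
Why: Horner–Wadsworth–Emmons olefination of an aromatic aldehyde with a stabilised phosphonate carbanion equilibrates before elimination and should therefore give the (E)-enoate.

Step 10
Reactants: 14 ethyl (E)-3-(ArB)prop-2-enoate
Product: 15 (E)-3-(ArB)prop-2-en-1-ol
Conditions: i-Bu2AlH (2.2 equiv), CH2Cl2, −78 °C; aqueous potassium sodium tartrate
Reagents that add atoms: none
Why: 1,2-Reduction of the conjugated ester with two equivalents of i-Bu2AlH at low temperature should give the (E)-allylic alcohol without touching the chromene alkene or the MOM ether.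

Step 11
Reactants: 15 (E)-3-(ArB)prop-2-en-1-ol
Product: 16 methyl (E)-3-(ArB)prop-2-enyl carbonate
Conditions: ClCO2Me, pyridine, CH2Cl2, 0 °C
Reagents that add atoms: methyl chloroformate, COC(=O)Cl
Why: Acylation of the primary alcohol with a chloroformate in the presence of pyridine installs the carbonate leaving group under basic conditions, which the acid-sensitive, electron-rich cinnamyl system tolerates.

**Union and end game (steps 12–17)**

Step 12
Reactants: 8 2-iodo-5-methoxy-3-(methoxymethoxy)-6-(3-methylbut-2-enyl)phenol; 16 methyl (E)-3-(ArB)prop-2-enyl carbonate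
Product: 18 (S)-3-(ArA–O)-3-(ArB)prop-1-ene, via lithium aryloxide 17 (not isolated)
Conditions: 8, LiOt-Bu (1.0 equiv), THF, 0 °C; then 16, [Ir(cod)Cl]2 (2 mol %), (Sa,Sc,Sc)-O,O'-(1,1'-binaphthalene-2,2'-diyl) N,N-bis[1-(2-methoxyphenyl)ethyl]phosphoramidite (4 mol %, pre-activated with n-PrNH2), THF, rt
Reagents that add atoms: lithium tert-butoxide, CC(C)(C)O[Li] (its lithium is found only in 17)
Why: Iridium-catalysed asymmetric allylic etherification, in which the cyclometallated iridium–phosphoramidite complex ionises the linear carbonate to an allyl complex that the aryloxide attacks anti to the metal at the aryl-bearing terminus, should give the branched ether with C2 set as (S) by the ligand-controlled face of attack, and the 2-methoxyphenyl ligand variant is chosen because it copes best with ortho-substituted cinnamyl electrophiles.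

Step 13
Reactants: 18 (S)-3-(ArA–O)-3-(ArB)prop-1-ene
Product: 20 (S)-3-(ArA–O)-3-(ArB)propan-1-ol, via B-alkyl-9-BBN adduct 19 (not isolated)
Conditions: 9-BBN (1.3 equiv), THF, 0 °C to rt; then 30% H2O2, 2 M NaOH, 0 °C
Reagents that add atoms: 9-borabicyclo[3.3.1]nonane, B1C2CCCC1CCC2 (boron and its bicycle are found only in 19); hydrogen peroxide, OO
Why: Hydroboration–oxidation with 9-BBN places boron on the terminal carbon of the monosubstituted vinyl group far faster than it attacks the trisubstituted prenyl or the cis-disubstituted chromene alkene, and cold alkaline peroxide then replaces boron by hydroxyl without touching C2 or the aryl iodide.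

Step 14
Reactants: 20 (S)-3-(ArA–O)-3-(ArB)propan-1-ol
Product: 22 (S)-3-(ArA–O)-3-(ArB)propanoic acid, via aldehyde 21 (not isolated)
Conditions: TEMPO (20 mol %), PhI(OAc)2 (2.2 equiv), MeCN–aqueous NaH2PO4/Na2HPO4 buffer (pH 7), 0 °C to rt
Reagents that add atoms: water, O
Why: TEMPO/PhI(OAc)2 oxidation takes the primary alcohol through aldehyde 21 and its hydrate to the acid in a chlorine-free, near-neutral medium, which should spare the electron-rich rings and alkenes and offers no base to trigger β-elimination of the aryloxide.

Step 15
Reactants: 22 (S)-3-(ArA–O)-3-(ArB)propanoic acid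
Product: 24 (S)-3-(ArA–O)-3-(ArB)-N-methoxy-N-methylpropanamide, via acyl imidazolide 23 (not isolated)
Conditions: CDI, CH2Cl2, 0 °C to rt; then MeNHOMe·HCl, rt
Reagents that add atoms: 1,1'-carbonyldiimidazole, O=C(n1ccnc1)n1ccnc1 (its imidazole is found only in 23); N,O-dimethylhydroxylamine hydrochloride, CNOC.Cl
Why: Amide coupling through the acyl imidazolide needs no added base, since the imidazole already present frees the amine from its hydrochloride, so the medium should stay too weakly basic for β-elimination of the aryloxide and C2 is untouched.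

Step 16
Reactants: 24 (S)-3-(ArA–O)-3-(ArB)-N-methoxy-N-methylpropanamide
Product: 27 (2S)-flavanone bis-MOM ether, via aryllithium 25 (not isolated), via lithium hemiaminal 26 (not isolated)
Conditions: n-BuLi (1.1 equiv, slow addition), THF (0.02 M), −78 °C; AcOH in THF at −78 °C, then aqueous NaH2PO4/Na2HPO4 buffer
Reagents that add atoms: n-butyllithium, [Li]CCCC (its lithium is found only in 25 and 26)
Why: n-BuLi attacks the iodine of 24 in an exchange that at −78 °C outruns both addition to the amide and removal of an α-proton, and it gives aryllithium 25, whose C4a–Li bond is held by the MOM oxygen at C5. The carbanion then adds to the tethered amide carbonyl in a 6-exo-trig closure that forms C4–C4a and ring C. The result is the N,O-chelated lithium hemiaminal 26, which does not collapse in the cold, so no ketone is present that could enolise, accept a second nucleophile or expel the C8a aryloxide by retro-oxa-Michael opening. Acetic acid is added at −78 °C before warming, so that ketone 27 is released only into a neutral medium. The step is a Parham cyclisation joined to the Weinreb ketone synthesis, a known entry to chroman-4-ones from 2-haloaryl ethers of 3-hydroxy amides. No stereocentre is created in 27, since the C4 centre of 26 vanishes on collapse and C2 is a spectator, while regiochemistry is fixed by the position of the iodine and chemoselectivity by the fast-exchanging iodide, the low temperature and the intramolecular electrophile.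

Step 17
Reactants: 27 (2S)-flavanone bis-MOM ether
Product: 28 maackiaflavanone A
Conditions: HCl (ca. 0.5 M in MeOH), MeOH–CH2Cl2, 0 °C to rt; quench into aqueous NaH2PO4/Na2HPO4 buffer (pH 6–7)
Reagents that add atoms: none
Why: Acid-catalysed transacetalisation of both aryl MOM ethers to methanol should remove first the C5 ether next to the carbonyl and then the electron-rich ring B ether, with methanol trapping the methoxymethyl cation before it can alkylate a ring, and dilute acid at or below room temperature with a buffered quench should leave the prenyl group, the chromene and the C2–O1 bond, and with it the (S) configuration, intact.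

**Compound list**

1 | 5-methoxyresorcinol | COc1cc(O)cc(O)c1 | starting material
2 | 2-iodo-5-methoxybenzene-1,3-diol | COc1cc(O)c(I)c(O)c1 | intermediate
3 | 2-iodo-5-methoxy-3-(methoxymethoxy)phenol | COCOc1cc(OC)cc(O)c1I | intermediate
4 | 3-chloro-3-methylbut-1-yne | C#CC(C)(C)Cl | starting material
5 | 2-iodo-5-methoxy-1-(methoxymethoxy)-3-[(2-methylbut-3-yn-2-yl)oxy]benzene | COCOc1cc(OC)cc(OC(C)(C)C#C)c1I | intermediate
6 | 2-iodo-5-methoxy-1-(methoxymethoxy)-3-[(2-methylbut-3-en-2-yl)oxy]benzene | COCOc1cc(OC)cc(OC(C)(C)C=C)c1I | intermediate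
7 | 2-iodo-5-methoxy-3-(methoxymethoxy)-6-(3-methylbut-2-enyl)cyclohexa-2,4-dien-1-one (racemic, not isolated) | O=C1C(I)=C(OCOC)C=C(OC)C1CC=C(C)C | intermediate
8 | 2-iodo-5-methoxy-3-(methoxymethoxy)-6-(3-methylbut-2-enyl)phenol (ring A iodophenol) | COc1cc(OCOC)c(I)c(O)c1CC=C(C)C | intermediate
9 | 7-hydroxy-2,2-dimethylchroman-4-one (catalogue compound) | CC1(C)CC(=O)c2ccc(O)cc2O1 | starting material
10 | 2,2-dimethylchromane-4,7-diol (racemic, not isolated) | CC1(C)CC(O)c2ccc(O)cc2O1 | intermediate
11 | 2,2-dimethyl-2H-chromen-7-ol | CC1(C)C=Cc2ccc(O)cc2O1 | intermediate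
12 | 7-hydroxy-2,2-dimethyl-2H-chromene-6-carbaldehyde | CC1(C)C=Cc2cc(C=O)c(O)cc2O1 | intermediate
13 | 7-(methoxymethoxy)-2,2-dimethyl-2H-chromene-6-carbaldehyde | CC1(C)C=Cc2cc(C=O)c(OCOC)cc2O1 | intermediate
14 | ethyl (E)-3-[7-(methoxymethoxy)-2,2-dimethyl-2H-chromen-6-yl]prop-2-enoate | CCOC(=O)/C=C/c1cc2C=CC(C)(C)Oc2cc1OCOC | intermediate
15 | (E)-3-[7-(methoxymethoxy)-2,2-dimethyl-2H-chromen-6-yl]prop-2-en-1-ol | OC/C=C/c1cc2C=CC(C)(C)Oc2cc1OCOC | intermediate
16 | methyl (E)-3-[7-(methoxymethoxy)-2,2-dimethyl-2H-chromen-6-yl]prop-2-enyl carbonate | COC(=O)OC/C=C/c1cc2C=CC(C)(C)Oc2cc1OCOC | intermediate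
17 | lithium 2-iodo-5-methoxy-3-(methoxymethoxy)-6-(3-methylbut-2-enyl)phenoxide (not isolated) | [Li]Oc1c(I)c(OCOC)cc(OC)c1CC=C(C)C | intermediate
18 | (S)-branched allyl aryl ether, 3-(ArA–O)-3-(ArB)prop-1-ene | COc1cc(OCOC)c(I)c(c1CC=C(C)C)O[C@H](c1cc3c(cc1OCOC)OC(C)(C)C=C3)C=C | intermediate
19 | (S)-B-[3-(ArA–O)-3-(ArB)propyl]-9-borabicyclo[3.3.1]nonane (not isolated) | COc1cc(OCOC)c(I)c(c1CC=C(C)C)O[C@H](c1cc3c(cc1OCOC)OC(C)(C)C=C3)CCB1C2CCCC1CCC2 | intermediate
20 | (S)-3-(ArA–O)-3-(ArB)propan-1-ol | COc1cc(OCOC)c(I)c(c1CC=C(C)C)O[C@H](c1cc3c(cc1OCOC)OC(C)(C)C=C3)CCO | intermediate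
21 | (S)-3-(ArA–O)-3-(ArB)propanal (not isolated) | COc1cc(OCOC)c(I)c(c1CC=C(C)C)O[C@H](c1cc3c(cc1OCOC)OC(C)(C)C=C3)CC=O | intermediate
22 | (S)-3-(ArA–O)-3-(ArB)propanoic acid | COc1cc(OCOC)c(I)c(c1CC=C(C)C)O[C@H](c1cc3c(cc1OCOC)OC(C)(C)C=C3)CC(=O)O | intermediate
23 | (S)-3-(ArA–O)-3-(ArB)-1-(imidazol-1-yl)propan-1-one (not isolated) | COc1cc(OCOC)c(I)c(c1CC=C(C)C)O[C@H](c1cc3c(cc1OCOC)OC(C)(C)C=C3)CC(=O)n1ccnc1 | intermediate
24 | (S)-3-(ArA–O)-3-(ArB)-N-methoxy-N-methylpropanamide (key-step precursor) | COc1cc(OCOC)c(I)c(c1CC=C(C)C)O[C@H](c1cc3c(cc1OCOC)OC(C)(C)C=C3)CC(=O)N(C)OC | intermediate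
25 | C4a aryllithium derived from 24 (not isolated) | COc1cc(OCOC)c([Li])c(c1CC=C(C)C)O[C@H](c1cc3c(cc1OCOC)OC(C)(C)C=C3)CC(=O)N(C)OC | intermediate
26 | lithium salt of the C4 hemiaminal, (2S), C4 undefined (not isolated) | COc1cc(OCOC)c2c(c1CC=C(C)C)O[C@H](c1cc3c(cc1OCOC)OC(C)(C)C=C3)CC2(O[Li])N(C)OC | intermediate
27 | (2S)-7-methoxy-5-(methoxymethoxy)-2-(ArB)-8-(3-methylbut-2-enyl)chroman-4-one (flavanone bis-MOM ether) | COc1cc(OCOC)c2c(c1CC=C(C)C)O[C@H](c1cc3c(cc1OCOC)OC(C)(C)C=C3)CC2=O | intermediate
28 | maackiaflavanone A, (2S) | COc1cc(O)c2c(c1CC=C(C)C)O[C@H](c1cc3c(cc1O)OC(C)(C)C=C3)CC2=O | target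

**Step count**

Total step count: 17.
Longest linear sequence: 12 steps (steps 6–17, from 9). The ring A branch runs 11 steps (steps 1–5 and 12–17).

**Steps most likely to fail**

**Step 16.**
- What may go wrong: an α-methylene proton could be transferred to n-BuLi or to the aryllithium, followed by β-elimination of the aryloxide. The aryllithium could also be protonated before it cyclises.
- Fallback: a non-basic arylchromium addition to an aldehyde replaces the aryllithium acylation and makes the same C4–C4a bond.
- It sets out from alcohol 20, which is oxidised with Dess–Martin periodinane and NaHCO3 in CH2Cl2 to aldehyde 21, now isolated.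
- CrCl2 (excess) with catalytic NiCl2 in DMF at room temperature, an intramolecular Nozaki–Hiyama–Kishi reaction, should insert at the C4a–I bond and add to the aldehyde. This gives the (2S)-flavan-4-ol bis-MOM ether F1 as a mixture of C4 epimers.
- A second Dess–Martin oxidation erases the C4 centre and comes back to the route at 27.

**Step 12.**
- What may go wrong: the doubly ortho-substituted aryloxide could attack slowly, material could leak to the linear ether, and the catalyst could re-ionise the electron-rich branched ether and erode its enantiopurity.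
- Fallback: C2 is set by ketone reduction and the C2–O1 bond is made by inversion.
- It sets out from aldehyde 13. The lithium enolate of N-methoxy-N-methylacetamide (LDA, THF, −78 °C) should give the racemic β-hydroxy Weinreb amide F2.
- MnO2 in CH2Cl2 should oxidise this benzylic alcohol to the β-keto Weinreb amide F3.
- Asymmetric transfer hydrogenation with RuCl[(R,R)-TsDPEN](p-cymene) in HCO2H–Et3N should give the (R)-β-hydroxy Weinreb amide F4.
- Mitsunobu etherification of F4 with phenol 8 (PPh3, DIAD, toluene, −20 °C, an apolar cold medium that disfavours ionisation) inverts the centre. It comes back to the route at 24 and bypasses steps 9–15.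

**Step 17.**
- What may go wrong: acid could ionise the C2–O1 bond and the ring could reclose with loss of configuration. Acid could also add methanol to, or oligomerise, the electron-rich chromene.
- Fallback: Brønsted acid solvolysis is replaced by silyl transfer in an amine-buffered medium followed by neutral hydrolysis.
- It sets out from 27. TMSOTf and 2,2'-bipyridyl in MeCN at 0 °C should exchange both aryl MOM ethers for silyl ethers and give the bis(trimethylsilyl) ether F5.
- Adding water to the same flask hydrolyses the aryl silyl ethers and comes back to the route at 28.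

**Further compounds**

F1 | step 16 | (2S)-flavan-4-ol bis-MOM ether (C4 epimers) | COc1cc(OCOC)c2c(c1CC=C(C)C)O[C@H](c1cc3c(cc1OCOC)OC(C)(C)C=C3)CC2O
F2 | step 12 | racemic β-hydroxy Weinreb amide, 3-hydroxy-N-methoxy-N-methyl-3-(ArB)propanamide | CON(C)C(=O)CC(O)c1cc2C=CC(C)(C)Oc2cc1OCOC
F3 | step 12 | β-keto Weinreb amide, N-methoxy-N-methyl-3-oxo-3-(ArB)propanamide | CON(C)C(=O)CC(=O)c1cc2C=CC(C)(C)Oc2cc1OCOC
F4 | step 12 | (R)-β-hydroxy Weinreb amide | CON(C)C(=O)C[C@@H](O)c1cc2C=CC(C)(C)Oc2cc1OCOC
F5 | step 17 | bis(trimethylsilyl) ether of maackiaflavanone A, (2S) | COc1cc(O[Si](C)(C)C)c2c(c1CC=C(C)C)O[C@H](c1cc3c(cc1O[Si](C)(C)C)OC(C)(C)C=C3)CC2=O
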